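## Retrosynthetic overview

1. The target comes from its tris-MOM ether by acetal cleavage in the last step.
2. The whole side chain is installed in one flask on a 3'-bromoisoflavone. An enantioselective Pd-catalysed conjunctive cross-coupling joins the aryl bromide, a vinyl boronate and an isopropenyl Grignard reagent, forming the Ar–CH2 bond, the CH–C(CH3)=CH2 bond and the R stereocentre. C–B oxidation then gives the alcohol.
3. This avoids the usual prenyl group, epoxidation/isomerisation and Suzuki coupling.
4. The bromoisoflavone comes from phloroglucinol, 3-bromo-4-hydroxyphenylacetic acid and one carbon from DMF.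
5. Ring order: rings A and B are bought; ring C (the pyranone) is the only ring formed, in step 1.

Assumption: the (Sp,Sp) ligand antipode is taken to deliver the R boronate; if the sense proves opposite, the (Rp,Rp) antipode is used with nothing else changed.

## Route

Step 1
Reactants: 1 phloroglucinol (benzene-1,3,5-triol); 2 2-(3-bromo-4-hydroxyphenyl)acetic acid
Product: 4 3-(3-bromo-4-hydroxyphenyl)-5,7-dihydroxy-4H-chromen-4-one (3'-bromogenistein), via deoxybenzoin 3 (not isolated)
Conditions: BF3·OEt2 (solvent), 85 °C, 1.5 h; then DMF, MsCl, 70 °C, 2 h; aq. NaOAc work-up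
Reagents that add atoms: N,N-dimethylformamide, CN(C)C=O (supplies C-2 of the chromone)
Why: Friedel–Crafts C-acylation of the symmetric triol by the BF3-activated acid can give only one mono-ketone 3, whose BF3-chelated enol is C-formylated by the DMF/MsCl Vilsmeier-type reagent and closes onto the ortho hydroxyl with loss of dimethylamine (one-pot deoxybenzoin isoflavone synthesis, tolerant of aryl bromides).

Step 2
Reactants: 4 3'-bromogenistein
Product: 5 3-[3-bromo-4-(methoxymethoxy)phenyl]-5,7-bis(methoxymethoxy)-4H-chromen-4-one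
Conditions: NaH (3.6 equiv), MOMCl (3.6 equiv), DMF, 0 °C to rt
Reagents that add atoms: chloromethyl methyl ether (MOMCl), COCCl
Why: Williamson-type O-alkylation of the three sodium phenoxides, with NaH chosen so that the hydrogen-bonded 5-OH is also capped, because any acidic O–H would protonate borate 8 in step 3.

Step 3
Reactants: 5 tris-MOM 3'-bromoisoflavone; 6 vinylboronic acid pinacol ester; 7 isopropenylmagnesium bromide
Product: 10 3-{3-[(2R)-2-hydroxy-3-methylbut-3-en-1-yl]-4-(methoxymethoxy)phenyl}-5,7-bis(methoxymethoxy)-4H-chromen-4-one, via borate complex 8 (not isolated), via allylboronate 9 (not isolated)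
Conditions: 6 (1.6 equiv), 7 (1.5 equiv), THF, 0 °C to rt, 30 min; then NaOTf (NaOSO2CF3, 3 equiv), 5 (1.0 equiv), Pd(OAc)2 (3 mol%), (Sp,Sp)-1,1'-bis[bis(3,5-dimethylphenyl)phosphino]-2,2'-bis[(R)-(dimethylamino)(phenyl)methyl]ferrocene (a MandyPhos ligand, 3.6 mol%), THF, 60 °C, 16 h; then pH 7 phosphate buffer, 30% H2O2, 0 °C to rt
Reagents that add atoms: hydrogen peroxide, OO (oxygen of the new hydroxyl); the five side-chain carbons come from numbered reactants 6, C=CB1OC(C)(C)C(C)(C)O1, and 7, CC(=C)[Mg]Br
Why: Enantioselective palladium-catalysed conjunctive cross-coupling: zerovalent palladium inserts into the C–Br bond (NaOTf removes bromide as NaBr to leave a cationic arylpalladium), which binds the less substituted vinyl group of 8 and triggers a 1,2-metallate shift of the isopropenyl group from boron to the α-carbon anti to palladium, reductive elimination then gives ArCH2–CH(Bpin)–C(CH3)=CH2 with the boron-bearing carbon set as R by the chiral bisphosphine, and buffered peroxide replaces boron by OH with retention while the weakly nucleophilic borate leaves the chromone and MOM ethers untouched.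

Step 4
Reactants: 10 tris-MOM (R)-allylic alcohol
Product: 11 5,7-dihydroxy-3-{4-hydroxy-3-[(2R)-2-hydroxy-3-methylbut-3-en-1-yl]phenyl}-4H-chromen-4-one (target, CNP0116701.1)
Conditions: HCl (1 M), MeOH/THF, 40 °C, followed by LC-MS and stopped at full conversion
Reagents that add atoms: none
Why: Acid-catalysed acetal exchange with methanol removes the three aryl MOM ethers as dimethoxymethane, while protonation of the 1,1-disubstituted alkene (slowed by the adjacent hydroxyl) and ionisation of the secondary allylic alcohol should be much slower in dilute acid at 40 °C, so the stereocentre is untouched.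

## Compound list

1 | phloroglucinol (benzene-1,3,5-triol) | Oc1cc(O)cc(O)c1 | starting material
2 | 2-(3-bromo-4-hydroxyphenyl)acetic acid | OC(=O)Cc1ccc(O)c(Br)c1 | starting material
3 | 2-(3-bromo-4-hydroxyphenyl)-1-(2,4,6-trihydroxyphenyl)ethan-1-one (deoxybenzoin) | O=C(Cc1ccc(O)c(Br)c1)c1c(O)cc(O)cc1O | intermediate
4 | 3-(3-bromo-4-hydroxyphenyl)-5,7-dihydroxy-4H-chromen-4-one (3'-bromogenistein) | O=c1c(-c2ccc(O)c(Br)c2)coc2cc(O)cc(O)c12 | intermediate
5 | 3-[3-bromo-4-(methoxymethoxy)phenyl]-5,7-bis(methoxymethoxy)-4H-chromen-4-one | COCOc1cc(OCOC)c2c(c1)occ(-c1ccc(OCOC)c(Br)c1)c2=O | intermediate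
6 | vinylboronic acid pinacol ester (2-ethenyl-4,4,5,5-tetramethyl-1,3,2-dioxaborolane) | C=CB1OC(C)(C)C(C)(C)O1 | starting material
7 | isopropenylmagnesium bromide (THF solution) | CC(=C)[Mg]Br | starting material
8 | bromomagnesium ethenyl(prop-1-en-2-yl)(pinacolato)borate (borate complex) | C=C[B-]1(C(C)=C)OC(C)(C)C(C)(C)O1.[Mg+]Br | intermediate
9 | 3-{4-(methoxymethoxy)-3-[(2R)-3-methyl-2-(4,4,5,5-tetramethyl-1,3,2-dioxaborolan-2-yl)but-3-en-1-yl]phenyl}-5,7-bis(methoxymethoxy)-4H-chromen-4-one (allylboronate) | C=C(C)[C@H](B1OC(C)(C)C(C)(C)O1)Cc1cc(-c2coc3cc(OCOC)cc(OCOC)c3c2=O)ccc1OCOC | intermediate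
10 | 3-{3-[(2R)-2-hydroxy-3-methylbut-3-en-1-yl]-4-(methoxymethoxy)phenyl}-5,7-bis(methoxymethoxy)-4H-chromen-4-one | C=C(C)[C@H](O)Cc1cc(-c2coc3cc(OCOC)cc(OCOC)c3c2=O)ccc1OCOC | intermediate
11 | 5,7-dihydroxy-3-{4-hydroxy-3-[(2R)-2-hydroxy-3-methylbut-3-en-1-yl]phenyl}-4H-chromen-4-one | C=C(C)[C@H](O)Cc1cc(-c2coc3cc(O)cc(O)c3c2=O)ccc1O | target

## Step count and risks

Total step count: 4. Longest linear sequence: 4 steps (1 + 2 → 4 → 5 → 10 → 11).

**Step 3 (most likely to fail).** The risks are direct Suzuki-type transfer of a vinyl or isopropenyl group, bromide inhibition of the cationic palladium pathway, slow oxidative addition next to the ortho OMOM group, and an enantiomer ratio below the usual range. The absolute sense must be confirmed on 10 (Mosher esters).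

The fallback sets out from 5 and comes back at 10, replacing the three-component coupling by an aldehyde alkenylation. Stille coupling of 5 with allyltributylstannane (Pd(PPh3)4, toluene, 100 °C) gives 3-[3-allyl-4-(methoxymethoxy)phenyl]-5,7-bis(methoxymethoxy)-4H-chromen-4-one F1. Lemieux–Johnson cleavage of its terminal alkene (OsO4 cat., NaIO4, 2,6-lutidine, dioxane/H2O), which is far more electron-rich than the chromone double bond, gives 2-{5-[5,7-bis(methoxymethoxy)-4-oxo-4H-chromen-3-yl]-2-(methoxymethoxy)phenyl}acetaldehyde F2. A catalytic asymmetric Nozaki–Hiyama–Kishi coupling of F2 with 2-bromopropene (CrCl2 cat. with a chiral sulfonamide–oxazoline ligand, NiCl2·(2,9-dimethyl-1,10-phenanthroline) cat., Mn, Cp2ZrCl2, LiCl, MeCN, rt) adds the isopropenyl group to the aldehyde under ligand control and gives 10; the non-basic organochromium reagent tolerates the enolisable aldehyde and the chromone.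

**Step 4.** The risk is acid-promoted loss of the side chain: protonation of the isopropenyl group followed by 6-endo capture by the freed 4'-OH would give a 2,2-dimethylchroman-3-ol, or a semipinacol shift would give a ketone.

The fallback sets out from 4 and comes back at 11, replacing the acetal protecting groups by fluoride-labile ones so that no acid is used after the side chain is in place. Silylation of 4 (TBSOTf, 2,6-lutidine, CH2Cl2, 0 °C to rt) gives 3-[3-bromo-4-(tert-butyldimethylsilyloxy)phenyl]-5,7-bis(tert-butyldimethylsilyloxy)-4H-chromen-4-one F3. The same conjunctive coupling with 8 gives the tris-TBS (R)-allylboronate F4, which is oxidised in the flask to the tris-TBS (R)-allylic alcohol F5. Treatment of F5 with TBAF/AcOH (THF, 0 °C) gives 11.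

**Step 1.** The risk is a low yield or difficult purification of the polar tetrahydroxy bromide from the one-pot BF3/DMF/MsCl sequence.

The fallback sets out from 1 and comes back at 4, passing through 3, which is now isolated. It uses a nitrile electrophile and a Lewis-acid-free ring closure. NBS bromination of commercial 4-hydroxyphenylacetonitrile (MeCN, 0 °C) gives 3-bromo-4-hydroxyphenylacetonitrile F6. Houben–Hoesch reaction of 1 with F6 (ZnCl2, HCl gas, Et2O, 0 °C) precipitates 2-(3-bromo-4-hydroxyphenyl)-1-(2,4,6-trihydroxyphenyl)ethan-1-iminium chloride F7. Hydrolysis of F7 in hot water gives 3, which is closed to 4 with N,N-dimethylformamide dimethyl acetal (THF, reflux).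

## Further compounds

F1 | step 3 | 3-[3-allyl-4-(methoxymethoxy)phenyl]-5,7-bis(methoxymethoxy)-4H-chromen-4-one | C=CCc1cc(-c2coc3cc(OCOC)cc(OCOC)c3c2=O)ccc1OCOC
F2 | step 3 | 2-{5-[5,7-bis(methoxymethoxy)-4-oxo-4H-chromen-3-yl]-2-(methoxymethoxy)phenyl}acetaldehyde | O=CCc1cc(-c2coc3cc(OCOC)cc(OCOC)c3c2=O)ccc1OCOC
F3 | step 4 | 3-[3-bromo-4-(tert-butyldimethylsilyloxy)phenyl]-5,7-bis(tert-butyldimethylsilyloxy)-4H-chromen-4-one | CC(C)(C)[Si](C)(C)Oc1cc(O[Si](C)(C)C(C)(C)C)c2c(c1)occ(-c1ccc(O[Si](C)(C)C(C)(C)C)c(Br)c1)c2=O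
F4 | step 4 | 3-{4-(tert-butyldimethylsilyloxy)-3-[(2R)-3-methyl-2-(4,4,5,5-tetramethyl-1,3,2-dioxaborolan-2-yl)but-3-en-1-yl]phenyl}-5,7-bis(tert-butyldimethylsilyloxy)-4H-chromen-4-one | C=C(C)[C@H](B1OC(C)(C)C(C)(C)O1)Cc1cc(-c2coc3cc(O[Si](C)(C)C(C)(C)C)cc(O[Si](C)(C)C(C)(C)C)c3c2=O)ccc1O[Si](C)(C)C(C)(C)C
F5 | step 4 | 3-{4-(tert-butyldimethylsilyloxy)-3-[(2R)-2-hydroxy-3-methylbut-3-en-1-yl]phenyl}-5,7-bis(tert-butyldimethylsilyloxy)-4H-chromen-4-one | C=C(C)[C@H](O)Cc1cc(-c2coc3cc(O[Si](C)(C)C(C)(C)C)cc(O[Si](C)(C)C(C)(C)C)c3c2=O)ccc1O[Si](C)(C)C(C)(C)C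
F6 | step 1 | 3-bromo-4-hydroxyphenylacetonitrile | N#CCc1ccc(O)c(Br)c1
F7 | step 1 | 2-(3-bromo-4-hydroxyphenyl)-1-(2,4,6-trihydroxyphenyl)ethan-1-iminium chloride | [NH2+]=C(Cc1ccc(O)c(Br)c1)c1c(O)cc(O)cc1O.[Cl-]
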